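**Retrosynthetic overview**
Target gibberellin 34 ⇐ 32 (C19 ethyl ester, C20 dioxolane) ⇐ enone 31 (Luche reduction sets the C15 carbinol; C17 comes from formaldehyde) ⇐ tetracyclic β-keto ester 27.
Key disconnection: C6–C8 (ring B) together with C15–C16 (ring D), by a Michael–Dieckmann cascade of the ring A–ring C diester 25. The enabling feature is the chain C7–C6–C8–C15: C6 and C8 are the α-carbons of the C7 carboxyl and of the C15 carbinol carbon (raised to an ester), so a C8 ester enolate can add to a C6=C7 nitroalkene (nitro = latent C7 carboxyl), and the same C15 ester is then acylated by C16 of the C13 side chain.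
25 ⇐ aldehyde 20 ⇐ alkoxymethylene Wittig/Claisen union of ring-A enone 9 and ring-C allylic alcohol 16, forming C9–C10 at the quaternary carbon that carries the C20 aldehyde.
9 from a catalytic asymmetric Diels–Alder reaction (sets C5) and an ester-enolate methylation (sets C4); 16 from cyclohex-2-enone by α′-alkylation, α-iodination, Luche reduction, lipase resolution and carbonylation.
Ring order: ring A (step 2); ring C (present in the starting enone); rings B and D together (step 17).

Key step: step 17

Remark: skeleton atoms are numbered as in gibberellane (C1–C20); the target is written as the open C20 aldehyde, which may equilibrate with its 19,20-lactol.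
Remark: the boron catalyst in step 2 is used as the enantiomer that delivers the drawn configuration. The enantiomer left unacylated by the lipase in step 10 is assumed as written; if it is opposite, the acetate is methanolysed in step 10.

Step 1
Reactants: 1 (E)-but-2-enal
Product: 2 (E)-tert-butyl(buta-1,3-dien-1-yloxy)dimethylsilane
Conditions: TBSOTf, Et3N, Et2O, 0 °C to rt
Reagents that add atoms: tert-butyldimethylsilyl triflate, CC(C)(C)[Si](C)(C)OS(=O)(=O)C(F)(F)F
Why: Soft enolisation of the enal toward the γ-carbon and O-silylation (silyl dienol ether formation) should give the electron-rich (E)-1-silyloxydiene needed for the cycloaddition.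

Step 2
Reactants: 2 (E)-tert-butyl(buta-1,3-dien-1-yloxy)dimethylsilane; 3 ethyl (E)-4-oxobut-2-enoate
Product: 4 ethyl 5-(tert-butyldimethylsilyloxy)-6-formylcyclohex-3-ene-1-carboxylate (OTBS and CHO cis, CHO and CO2Et trans)
Conditions: oxazaborolidinium triflimide catalyst [from α,α-diphenylprolinol, o-tolylboronic acid, HNTf2] (10 mol%, using the enantiomer that gives 4), CH2Cl2, −78 °C
Reagents that add atoms: none
Why: Catalytic asymmetric Diels–Alder reaction in which the chiral boron Lewis acid binds the formyl group, so that the silyloxy carbon ends next to the formyl-bearing carbon, endo approach puts OTBS cis to CHO, the E-dienophile gives the trans ester, and the catalyst face selectivity sets C5, the one centre of ring A that is carried through unchanged.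

Step 3
Reactants: 4 ethyl 5-(tert-butyldimethylsilyloxy)-6-formylcyclohex-3-ene-1-carboxylate
Product: 5 ethyl 5-(tert-butyldimethylsilyloxy)-6-(hydroxymethyl)cyclohex-3-ene-1-carboxylate
Conditions: NaBH4, EtOH, −20 °C
Reagents that add atoms: none
Why: Chemoselective NaBH4 reduction of the aldehyde beside the ester removes the acidic formyl α-hydrogen at C5 before any base is used, which secures the catalyst-set C5 centre.

Step 4
Reactants: 5 ethyl 5-(tert-butyldimethylsilyloxy)-6-(hydroxymethyl)cyclohex-3-ene-1-carboxylate
Product: 6 ethyl 6-[(benzyloxy)methyl]-5-(tert-butyldimethylsilyloxy)cyclohex-3-ene-1-carboxylate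
Conditions: BnBr, Ag2O, CH2Cl2, rt, dark
Reagents that add atoms: benzyl bromide, BrCc1ccccc1
Why: Williamson-type O-benzylation under neutral Ag2O activation protects the primary alcohol without an alkoxide that could attack the ester or shift the silyl group.

Step 5
Reactants: 6 ethyl 6-[(benzyloxy)methyl]-5-(tert-butyldimethylsilyloxy)cyclohex-3-ene-1-carboxylate
Product: 7 ethyl 6-[(benzyloxy)methyl]-5-(tert-butyldimethylsilyloxy)-1-methylcyclohex-3-ene-1-carboxylate (CO2Et cis and CH3 trans to CH2OBn)
Conditions: LiN(i-Pr)2, THF, −78 °C; MeI, −78 to −20 °C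
Reagents that add atoms: iodomethane, CI
Why: Ester-enolate alkylation in which iodomethane approaches C4 from the face opposite to both the C5 CH2OBn and the C10 OTBS groups, so the methyl group ends trans and the ester cis to C6, as the target requires.

Step 6
Reactants: 7 ethyl 6-[(benzyloxy)methyl]-5-(tert-butyldimethylsilyloxy)-1-methylcyclohex-3-ene-1-carboxylate
Product: 9 ethyl 6-[(benzyloxy)methyl]-1-methyl-5-oxocyclohex-3-ene-1-carboxylate (ring-A enone), via allylic alcohol 8 (not isolated)
Conditions: HF·pyridine, THF, 0 °C; then Dess–Martin periodinane, NaHCO3, CH2Cl2, 0 °C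
Reagents that add atoms: none
Why: Fluoride desilylation followed by Dess–Martin oxidation of the allylic alcohol should give the enone, the alcohol being oxidised at once because it stands 1,3-cis to the ester, and C5 is not enolised under these non-basic conditions.

Step 7
Reactants: 10 cyclohex-2-en-1-one; 11 methyl bromoacetate
Product: 12 methyl 2-(2-oxocyclohex-3-en-1-yl)acetate (racemic)
Conditions: LiN(i-Pr)2, THF, −78 °C; 11, DMPU, −78 to −40 °C
Reagents that add atoms: none
Why: Kinetic α′-deprotonation of the enone and SN2 alkylation of the cross-conjugated enolate install the acetate arm on the future C13 (its methylene is C16, its carboxyl carbon is excised in step 18), racemic at this stage.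

Step 8
Reactants: 12 methyl 2-(2-oxocyclohex-3-en-1-yl)acetate
Product: 13 methyl 2-(3-iodo-2-oxocyclohex-3-en-1-yl)acetate (racemic)
Conditions: I2, pyridine, CH2Cl2, 0 °C to rt
Reagents that add atoms: iodine, [I][I]
Why: α-Iodination of the enone by conjugate addition of pyridine, iodination of the enolate and elimination (Baylis–Hillman-type addition–elimination) places the handle for C15 on the future C8.

Step 9
Reactants: 13 methyl 2-(3-iodo-2-oxocyclohex-3-en-1-yl)acetate
Product: 14 methyl 2-(trans-2-hydroxy-3-iodocyclohex-3-en-1-yl)acetate (racemic)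
Conditions: NaBH4, CeCl3·7H2O, MeOH, −78 °C
Reagents that add atoms: none
Why: Luche 1,2-reduction in which hydride attacks axially, with the acetate arm equatorial, should give the trans alcohol (future C14–O trans to the C13 side chain).

Step 10
Reactants: 14 methyl 2-(trans-2-hydroxy-3-iodocyclohex-3-en-1-yl)acetate (racemic)
Product: 15 methyl 2-[(1S,2S)-2-hydroxy-3-iodocyclohex-3-en-1-yl]acetate
Conditions: Burkholderia cepacia lipase, vinyl acetate, t-BuOMe, 30 °C, to about 50% conversion
Reagents that add atoms: none
Why: Lipase-catalysed transesterification (kinetic resolution) acetylates one enantiomer of the secondary allylic alcohol, leaving the required (1S,2S)-alcohol to be separated from the (1R,2R)-acetate.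

Step 11
Reactants: 15 methyl 2-[(1S,2S)-2-hydroxy-3-iodocyclohex-3-en-1-yl]acetate
Product: 16 methyl (5S,6S)-6-hydroxy-5-(2-methoxy-2-oxoethyl)cyclohex-1-ene-1-carboxylate
Conditions: Pd(OAc)2 (5 mol%), PPh3, CO (1 atm), MeOH, Et3N, DMF, 60 °C
Reagents that add atoms: carbon monoxide, [C-]#[O+]; methanol, CO
Why: Palladium-catalysed methoxycarbonylation (oxidative addition of zerovalent palladium to the vinyl iodide, CO insertion, methanolysis) turns the iodide into the C15 ester without touching the two stereocentres.

Step 12
Reactants: 16 methyl (5S,6S)-6-hydroxy-5-(2-methoxy-2-oxoethyl)cyclohex-1-ene-1-carboxylate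
Product: 18 ({[(1S,6S)-2-(methoxycarbonyl)-6-(2-methoxy-2-oxoethyl)cyclohex-2-en-1-yl]oxy}methyl)triphenylphosphonium chloride, via chloromethyl ether 17 (not isolated)
Conditions: (CH2O)n, Me3SiCl, CH2Cl2, 0 °C to rt; then PPh3, toluene, 60 °C
Reagents that add atoms: formaldehyde (as paraformaldehyde), C=O; chlorotrimethylsilane, C[Si](C)(C)Cl; triphenylphosphine, c1ccc(cc1)P(c1ccccc1)c1ccccc1
Why: Chloromethylation of the alcohol (hemiacetal formation and chloride exchange) followed by SN2 quaternisation of PPh3 gives the alkoxymethylphosphonium salt for the olefination.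

Step 13
Reactants: 18 alkoxymethylphosphonium chloride; 9 ring-A enone
Product: 20 ethyl 6-[(benzyloxy)methyl]-5-formyl-5-[2-(methoxycarbonyl)-4-(2-methoxy-2-oxoethyl)cyclohex-2-en-1-yl]-1-methylcyclohex-3-ene-1-carboxylate, via allyl dienol ether 19 (not isolated)
Conditions: KN(SiMe3)2, THF, −78 °C; 9, −78 to 0 °C; then xylene, 140 °C
Reagents that add atoms: none
Why: Wittig olefination of the ketone with the alkoxymethylene ylide gives the allyl vinyl ether, whose Claisen rearrangement forms the C9–C10 bond, C9 being set by suprafacial chirality transfer from the C14–O centre and C10 by bond formation on the ring-A face opposite to the C5 CH2OBn group, which puts the new formyl group (C20) cis to the C19 ester.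

Step 14
Reactants: 20 ring A–ring C aldehyde
Product: 21 the C20 1,3-dioxolane of 20
Conditions: Me3SiOCH2CH2OSiMe3, Me3SiOTf (5 mol%), CH2Cl2, −78 to −20 °C
Reagents that add atoms: 1,2-bis(trimethylsilyloxy)ethane, C[Si](C)(C)OCCO[Si](C)(C)C
Why: Silyl-triflate-catalysed acetalisation of the neopentyl aldehyde with the bis-silylated glycol needs no water removal, leaves esters and alkenes intact, and masks C20 through the later base, nitrite and hydride steps.

Step 15
Reactants: 21 dioxolane
Product: 23 ethyl 5-(1,3-dioxolan-2-yl)-6-formyl-5-[2-(methoxycarbonyl)-4-(2-methoxy-2-oxoethyl)cyclohexyl]-1-methylcyclohexane-1-carboxylate, via hydroxy triester 22 (not isolated)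
Conditions: H2 (4 atm), Pd(OH)2 on carbon, EtOAc, rt; then Dess–Martin periodinane, NaHCO3, CH2Cl2, 0 °C
Reagents that add atoms: none
Why: Heterogeneous hydrogenation saturates C1=C2 and C8=C14 and hydrogenolyses the benzyl ether in one operation, hydrogen adding to C8 from the face opposite to the C10-bearing substituent on C9 so that the C15 ester is trans to the C13 side chain, and the freed primary alcohol is oxidised at once (Dess–Martin oxidation) to forestall lactonisation onto the C19 ester.

Step 16
Reactants: 23 C6 aldehyde
Product: 25 ethyl 5-(1,3-dioxolan-2-yl)-5-[2-(methoxycarbonyl)-4-(2-methoxy-2-oxoethyl)cyclohexyl]-1-methyl-6-[(E)-2-nitroethenyl]cyclohexane-1-carboxylate, via nitro alcohol 24 (not isolated)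
Conditions: CH3NO2, 1,1,3,3-tetramethylguanidine (10 mol%), 0 °C; then MsCl, Et3N, CH2Cl2, −20 to 0 °C
Reagents that add atoms: nitromethane, C[N+](=O)[O-]
Why: Henry (nitroaldol) addition of nitromethane and E1cB elimination of the mesylate should give the conjugated (E)-nitroalkene, which attaches C7 in latent carboxyl form.

Step 17
Reactants: 25 (E)-nitroalkene triester
Product: 27 tetracyclic β-keto ester (gibberellane skeleton with 15-oxo, 16-CO2Me, C7 as CH2NO2, 19-ethyl ester, C20 dioxolane), via Michael adduct 26 (not isolated)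
Conditions: KN(SiMe3)2 (3.2 equiv), THF, −78 to 0 °C; AcOH, −78 °C
Reagents that add atoms: none
Why: Excess base turns both methyl esters into enolates, of which only the C8 enolate can reach the nitroalkene through a five-membered transition state, so intramolecular Michael addition of C8 to C6 (5-exo-trig) closes ring B and forms the C6–C8 bond; the C16 enolate then attacks the C15 ester, now held 1,3-diaxial to it on ring C (Dieckmann condensation, 5-exo-trig), and closes ring D, the whole being a Michael–Dieckmann (Michael–Claisen) cascade of the kind used to build polycyclic β-keto esters. The quaternary C8 centre is set by the ring system, because the three-atom tether from C9 can deliver C6 only to the face of ring C that carries C10, which gives the cis B/C fusion of the target and turns the C15 ester to the face of the C13 side chain. C6 is set by the nitroalkene rotamer in which the C5 hydrogen eclipses the double bond, which keeps C7 away from the quaternary C4 and places it cis to the C5 hydrogen as in the target; C16 is an enolised β-keto ester carbon and carries no lasting stereochemistry. The step needs the Michael addition to come before the Dieckmann closure, and this is secured twice: an ester that is present as its enolate is no acylating agent, so the C15 ester becomes electrophilic only after C8 has been quaternised, and before that point ring D could close only from a ring-C chair with three axial substituents. Acylation of the C8 enolate by the side-chain ester and all proton transfers are reversible, whereas the nitro-Michael step and the final deprotonation of the β-keto ester are not, so the system should funnel to 27.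

Step 18
Reactants: 27 tetracyclic β-keto ester
Product: 29 tetracyclic 15-ketone with C16 as CH2 (C7 as CH2NO2, 19-ethyl ester, C20 dioxolane), via β-keto acid 28 (not isolated)
Conditions: LiOH, THF/H2O, 40 °C; then AcOH (pH 4–5), 50 °C
Reagents that add atoms: none
Why: Saponification of the β-keto ester and decarboxylation of the β-keto acid through its six-membered transition state remove the activating carboxyl group, while the hindered C19 ethyl ester and the dioxolane should survive.

Step 19
Reactants: 29 nitro ketone
Product: 30 tetracyclic 15-ketone 7-carboxylic acid (19-ethyl ester, C20 dioxolane)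
Conditions: NaNO2, AcOH, DMSO, 35 °C
Reagents that add atoms: sodium nitrite, [Na+].[O-]N=O
Why: Nitrosative oxidation of the primary nitroalkane (via the nitrolic acid) converts CH2NO2 directly into the C7 carboxylic acid without an enolisable aldehyde stage, so C6 keeps its configuration.

Step 20
Reactants: 30 keto acid
Product: 31 16-methylene-15-ketone 7-acid (19-ethyl ester, C20 dioxolane)
Conditions: (CH2O)n, N-methylanilinium trifluoroacetate, THF, 65 °C
Reagents that add atoms: formaldehyde (as paraformaldehyde), C=O
Why: Mannich-type α-methylenation in which the anilinium salt delivers an iminium ion from formaldehyde to C16, the only enolisable position of the ketone, and β-elimination of the amine gives the exocyclic enone.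

Step 21
Reactants: 31 enone
Product: 32 15-hydroxy-16-methylene 7-acid (19-ethyl ester, C20 dioxolane; hydroxyl on the face turned toward C11)
Conditions: NaBH4, CeCl3·7H2O, MeOH, −78 °C
Reagents that add atoms: none
Why: Luche 1,2-reduction in which hydride enters C15 from the exo face of the bicyclo[3.2.1]octenone (the side of the one-carbon bridge C14), the endo face being screened by the axial hydrogen on C11, which should place the hydroxyl on the face turned toward C11 as in the target.

Step 22
Reactants: 32 allylic alcohol
Product: 34 the target gibberellin (15β-hydroxy-20-oxogibberell-16-ene-7,19-dioic acid), via C20 aldehyde 33 (not isolated)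
Conditions: Me3SiOTf, 2,4,6-collidine, CH2Cl2, 0 °C, then H2O; LiOH, THF/H2O, rt; 1 M HCl to pH 3
Reagents that add atoms: water, O; lithium hydroxide, [Li+].[OH-]
Why: Silyl triflate/collidine cleavage of the dioxolane (collidinium intermediate hydrolysed by water) frees the aldehyde under non-acidic conditions that spare the allylic alcohol, and hydroxide then cleaves the hindered C19 ethyl ester with anchimeric help from the 1,3-diaxial aldehyde hydrate (transient 19,20-lactol-lactone), the silyl groups being lost in the same aqueous base.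

**Compound list**
1 | (E)-but-2-enal | C/C=C/C=O | starting material
2 | (E)-tert-butyl(buta-1,3-dien-1-yloxy)dimethylsilane | C=C/C=C/O[Si](C)(C)C(C)(C)C | intermediate
3 | ethyl (E)-4-oxobut-2-enoate | CCOC(=O)/C=C/C=O | starting material
4 | ethyl 5-(tert-butyldimethylsilyloxy)-6-formylcyclohex-3-ene-1-carboxylate (OTBS/CHO cis, CHO/CO2Et trans) | CCOC(=O)[C@H]1CC=C[C@H](O[Si](C)(C)C(C)(C)C)[C@@H]1C=O | intermediate
5 | ethyl 5-(tert-butyldimethylsilyloxy)-6-(hydroxymethyl)cyclohex-3-ene-1-carboxylate | CCOC(=O)[C@H]1CC=C[C@H](O[Si](C)(C)C(C)(C)C)[C@@H]1CO | intermediate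
6 | ethyl 6-[(benzyloxy)methyl]-5-(tert-butyldimethylsilyloxy)cyclohex-3-ene-1-carboxylate | CCOC(=O)[C@H]1CC=C[C@H](O[Si](C)(C)C(C)(C)C)[C@@H]1COCc1ccccc1 | intermediate
7 | ethyl 6-[(benzyloxy)methyl]-5-(tert-butyldimethylsilyloxy)-1-methylcyclohex-3-ene-1-carboxylate (CO2Et cis, CH3 trans to CH2OBn) | CCOC(=O)[C@]1(C)CC=C[C@H](O[Si](C)(C)C(C)(C)C)[C@@H]1COCc1ccccc1 | intermediate
8 | ethyl 6-[(benzyloxy)methyl]-5-hydroxy-1-methylcyclohex-3-ene-1-carboxylate (not isolated) | CCOC(=O)[C@]1(C)CC=C[C@H](O)[C@@H]1COCc1ccccc1 | intermediate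
9 | ethyl 6-[(benzyloxy)methyl]-1-methyl-5-oxocyclohex-3-ene-1-carboxylate (ring-A enone) | CCOC(=O)[C@]1(C)CC=CC(=O)[C@@H]1COCc1ccccc1 | intermediate
10 | cyclohex-2-en-1-one | O=C1C=CCCC1 | starting material
11 | methyl bromoacetate | COC(=O)CBr | starting material
12 | methyl 2-(2-oxocyclohex-3-en-1-yl)acetate (racemic) | COC(=O)CC1CCC=CC1=O | intermediate
13 | methyl 2-(3-iodo-2-oxocyclohex-3-en-1-yl)acetate (racemic) | COC(=O)CC1CCC=C(I)C1=O | intermediate
14 | methyl 2-(trans-2-hydroxy-3-iodocyclohex-3-en-1-yl)acetate (racemate, both enantiomers written) | COC(=O)C[C@@H]1CCC=C(I)[C@H]1O.COC(=O)C[C@H]1CCC=C(I)[C@@H]1O | intermediate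
15 | methyl 2-[(1S,2S)-2-hydroxy-3-iodocyclohex-3-en-1-yl]acetate | COC(=O)C[C@@H]1CCC=C(I)[C@H]1O | intermediate
16 | methyl (5S,6S)-6-hydroxy-5-(2-methoxy-2-oxoethyl)cyclohex-1-ene-1-carboxylate | COC(=O)C[C@@H]1CCC=C(C(=O)OC)[C@H]1O | intermediate
17 | chloromethyl ether of 16 (not isolated) | COC(=O)C[C@@H]1CCC=C(C(=O)OC)[C@H]1OCCl | intermediate
18 | ({[(1S,6S)-2-(methoxycarbonyl)-6-(2-methoxy-2-oxoethyl)cyclohex-2-en-1-yl]oxy}methyl)triphenylphosphonium chloride | COC(=O)C[C@@H]1CCC=C(C(=O)OC)[C@H]1OC[P+](c1ccccc1)(c1ccccc1)c1ccccc1.[Cl-] | intermediate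
19 | allyl dienol ether from 9 and the ylide of 18 (E/Z mixture at C10=C20, geometry left open; not isolated) | CCOC(=O)[C@]1(C)CC=CC(=CO[C@H]2[C@H](CC(=O)OC)CCC=C2C(=O)OC)[C@@H]1COCc1ccccc1 | intermediate
20 | ethyl 6-[(benzyloxy)methyl]-5-formyl-5-[2-(methoxycarbonyl)-4-(2-methoxy-2-oxoethyl)cyclohex-2-en-1-yl]-1-methylcyclohex-3-ene-1-carboxylate (C4, C5, C9, C10, C13 as in the target) | COC(=O)C[C@@H]1CC[C@H](C(C(=O)OC)=C1)[C@]2(C=O)C=CC[C@@](C)(C(=O)OCC)[C@H]2COCc3ccccc3 | intermediate
21 | C20 1,3-dioxolane of 20 | COC(=O)C[C@@H]1CC[C@H](C(C(=O)OC)=C1)[C@]2(C3OCCO3)C=CC[C@@](C)(C(=O)OCC)[C@H]2COCc4ccccc4 | intermediate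
22 | ethyl 5-(1,3-dioxolan-2-yl)-6-(hydroxymethyl)-5-[2-(methoxycarbonyl)-4-(2-methoxy-2-oxoethyl)cyclohexyl]-1-methylcyclohexane-1-carboxylate (C15 ester trans to the C13 side chain; not isolated) | COC(=O)C[C@@H]1CC[C@H]([C@@H](C(=O)OC)C1)[C@]2(C3OCCO3)CCC[C@@](C)(C(=O)OCC)[C@H]2CO | intermediate
23 | the 6-formyl analogue of 22 (C6 aldehyde) | COC(=O)C[C@@H]1CC[C@H]([C@@H](C(=O)OC)C1)[C@]2(C3OCCO3)CCC[C@@](C)(C(=O)OCC)[C@H]2C=O | intermediate
24 | the 6-(1-hydroxy-2-nitroethyl) analogue (carbinol epimers; not isolated) | COC(=O)C[C@@H]1CC[C@H]([C@@H](C(=O)OC)C1)[C@]2(C3OCCO3)CCC[C@@](C)(C(=O)OCC)[C@H]2C(O)C[N+](=O)[O-] | intermediate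
25 | the 6-[(E)-2-nitroethenyl] analogue (cascade substrate) | COC(=O)C[C@@H]1CC[C@H]([C@@H](C(=O)OC)C1)[C@]2(C3OCCO3)CCC[C@@](C)(C(=O)OCC)[C@H]2/C=C/[N+](=O)[O-] | intermediate
26 | tricyclic Michael adduct (rings A, B, C; C6 bears CH2NO2, quaternary C8 bears CO2Me, C13 bears CH2CO2Me; not isolated) | COC(=O)C[C@@H]1CC[C@H]2[C@]3(C4OCCO4)CCC[C@@](C)(C(=O)OCC)[C@H]3[C@H](C[N+](=O)[O-])[C@]2(C1)C(=O)OC | intermediate
27 | tetracyclic β-keto ester (15-oxo, 16-CO2Me, C7 as CH2NO2, 19-ethyl ester, C20 dioxolane; C16 epimers/enol) | COC(=O)C1[C@@H]2CC[C@H]3[C@]4(C5OCCO5)CCC[C@@](C)(C(=O)OCC)[C@H]4[C@H](C[N+](=O)[O-])[C@]3(C2)C1=O | intermediate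
28 | β-keto acid from 27 (not isolated) | OC(=O)C1[C@@H]2CC[C@H]3[C@]4(C5OCCO5)CCC[C@@](C)(C(=O)OCC)[C@H]4[C@H](C[N+](=O)[O-])[C@]3(C2)C1=O | intermediate
29 | tetracyclic 15-ketone, C16 as CH2, C7 as CH2NO2 | C1[C@@H]2CC[C@H]3[C@]4(C5OCCO5)CCC[C@@](C)(C(=O)OCC)[C@H]4[C@H](C[N+](=O)[O-])[C@]3(C2)C1=O | intermediate
30 | tetracyclic 15-ketone 7-carboxylic acid | C1[C@@H]2CC[C@H]3[C@]4(C5OCCO5)CCC[C@@](C)(C(=O)OCC)[C@H]4[C@H](C(=O)O)[C@]3(C2)C1=O | intermediate
31 | 16-methylene-15-ketone 7-acid (19-ethyl ester, C20 dioxolane) | C=C1[C@@H]2CC[C@H]3[C@]4(C5OCCO5)CCC[C@@](C)(C(=O)OCC)[C@H]4[C@H](C(=O)O)[C@]3(C2)C1=O | intermediate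
32 | 15-hydroxy-16-methylene 7-acid (19-ethyl ester, C20 dioxolane) | C=C1[C@@H]2CC[C@H]3[C@]4(C5OCCO5)CCC[C@@](C)(C(=O)OCC)[C@H]4[C@H](C(=O)O)[C@]3(C2)[C@@H]1O | intermediate
33 | 19-ethyl ester of the target gibberellin (free C20 aldehyde; not isolated) | C=C1[C@@H]2CC[C@H]3[C@]4(C=O)CCC[C@@](C)(C(=O)OCC)[C@H]4[C@H](C(=O)O)[C@]3(C2)[C@@H]1O | intermediate
34 | the target gibberellin, 15β-hydroxy-20-oxogibberell-16-ene-7,19-dioic acid (C20 aldehyde, C7 and C19 carboxylic acids, 15-hydroxyl, 16-methylene) | C=C1[C@@H]2CC[C@H]3[C@]4(C=O)CCC[C@@](C)(C(=O)O)[C@H]4[C@H](C(=O)O)[C@]3(C2)[C@@H]1O | target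

Total step count: 22.
Longest linear sequence: 16 steps (steps 1–6 or steps 7–12, followed by steps 13–22).

**Steps most likely to fail**

Step 17. The hindered C8 enolate may form and add too slowly, so that deprotonation of the nitroalkene at its γ-carbon C5, base-induced polymerisation of the nitroalkene or ring closure in the wrong order takes over. The fallback sets out from 25 and returns at 27. Compound 25 is silylated with in-situ quench (KN(SiMe3)2 in the presence of Me3SiCl, THF, −100 °C) to the bis(trimethylsilyl ketene acetal) of 25 F1. TiCl2(O-i-Pr)2 in CH2Cl2 at −78 °C then promotes an intramolecular Mukaiyama–Michael addition of the C8 ketene acetal to the nitroalkene, which after aqueous work-up gives 26, now isolated. NaOMe in MeOH closes ring D by Dieckmann condensation to 27.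

Step 13. The bulky ylide may enolise the hindered enone or transfer a proton within itself instead of olefinating, and the facial selectivity at C10 may erode. The fallback sets out from 9 and returns at 20. Compound 9 is olefinated with the small ylide from (methoxymethyl)triphenylphosphonium chloride and KOt-Bu (THF, 0 °C) to the methyl dienol ether of 9 F2. Heating this with alcohol 16 and a trace of propionic acid in xylene at 140 °C, with removal of methanol, exchanges the enol ether through the mixed acetal to 19, which rearranges in the same flask to 20.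

Step 16. Retro-Henry reaction, lactonisation of the nitro-aldol onto the C19 ester, or epimerisation at C5 may intervene under the basic conditions at the very hindered aldehyde. The fallback sets out from 23 and returns at 25. Compound 23 is methylenated without base (Zn, CH2I2, TiCl4, THF/CH2Cl2, 0 °C) to the 6-ethenyl compound F3. The terminal alkene is then converted to the (E)-nitroalkene 25 by radical nitration–elimination with AgNO2 and TEMPO (1,2-dichloroethane, 70 °C).

Further compounds
F1 | step 17 | bis(trimethylsilyl ketene acetal) of 25, formed at the C15 ester and at the side-chain ester | COC(O[Si](C)(C)C)=C[C@@H]1CC[C@H](C(C1)=C(OC)O[Si](C)(C)C)[C@]2(C3OCCO3)CCC[C@@](C)(C(=O)OCC)[C@H]2/C=C/[N+](=O)[O-]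
F2 | step 13 | ethyl 6-[(benzyloxy)methyl]-5-(methoxymethylidene)-1-methylcyclohex-3-ene-1-carboxylate | CCOC(=O)[C@]1(C)CC=CC(=COC)[C@@H]1COCc1ccccc1
F3 | step 16 | ethyl 5-(1,3-dioxolan-2-yl)-6-ethenyl-5-[2-(methoxycarbonyl)-4-(2-methoxy-2-oxoethyl)cyclohexyl]-1-methylcyclohexane-1-carboxylate | COC(=O)C[C@@H]1CC[C@H]([C@@H](C(=O)OC)C1)[C@]2(C3OCCO3)CCC[C@@](C)(C(=O)OCC)[C@H]2C=C
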